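## Retrosynthetic overview

1. Glycybridin C (20) comes from its tris-MOM ether 19 by acetal cleavage.
2. The C-2 hydroxyl of 19 comes from reagent-controlled oxidation of the enolate of dihydrochalcone 17, which comes from chalcone 15 by 1,4-reduction.
3. Key C–C bond (C-2/C-3): intermolecular Claisen–Schmidt aldol condensation of acetophenone 7 with benzaldehyde 13.
4. Each prenyl group is built on 2,4-dihydroxyacetophenone (1) or 4-hydroxybenzaldehyde (8) by O-allylation, aromatic Claisen rearrangement and cross-metathesis with 2-methyl-2-butene.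
5. No ring is formed; ring A (from 1) and ring B (from 8) are bought intact.

Assumption: allyl bromide, MOMCl, 2-methyl-2-butene and the oxaziridine are commercial reagents, given with SMILES on the reagent line and not numbered.
Assumption: the sense of induction in step 11 is taken from the known behaviour of sodium (Z)-enolates of propiophenone and deoxybenzoin, recalled rather than looked up, and is to be confirmed on 19 (Mosher esters, chiral HPLC) before step 12.

## Route

Step 1
Reactants: 1 2,4-dihydroxyacetophenone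
Product: 2 1-[2-hydroxy-4-(prop-2-en-1-yloxy)phenyl]ethan-1-one
Conditions: allyl bromide (1.1 equiv), K2CO3 (1.5 equiv), acetone, reflux, 6 h
Reagents that add atoms: allyl bromide, C=CCBr
Why: Williamson etherification; the 2-OH is hydrogen-bonded to the acetyl carbonyl, so only the free, more acidic 4-OH is allylated.

Step 2
Reactants: 2 1-[2-hydroxy-4-(prop-2-en-1-yloxy)phenyl]ethan-1-one
Product: 4 1-[2,4-dihydroxy-3-(prop-2-en-1-yl)phenyl]ethan-1-one, via ortho-dienone 3 (not isolated)
Conditions: PhNEt2, 205 °C, Ar, 5 h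
Reagents that add atoms: none
Why: Aromatic Claisen rearrangement ([3,3]-sigmatropic shift, then tautomerisation); bond fixation in the chelated 2-hydroxyacetophenone directs the allyl group to C-3 between the two oxygens, the established outcome for this substrate.

Step 3
Reactants: 4 1-[2,4-dihydroxy-3-(prop-2-en-1-yl)phenyl]ethan-1-one
Product: 6 1-[2,4-bis(methoxymethoxy)-3-(prop-2-en-1-yl)phenyl]ethan-1-one, via disodium diphenoxide 5 (not isolated)
Conditions: NaH (2.4 equiv), DMF, 0 °C, 30 min; MOMCl (2.6 equiv), 0 °C → rt, 3 h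
Reagents that add atoms: chloromethyl methyl ether (MOMCl), COCCl
Why: Williamson-type O-alkylation of the preformed diphenoxide by the very reactive chloromethyl ether protects even the hindered, chelated 2-OH as a base-stable acetal.

Step 4
Reactants: 6 1-[2,4-bis(methoxymethoxy)-3-(prop-2-en-1-yl)phenyl]ethan-1-one
Product: 7 1-[2,4-bis(methoxymethoxy)-3-(3-methylbut-2-en-1-yl)phenyl]ethan-1-one
Conditions: second-generation Grubbs catalyst RuCl2(H2IMes)(PCy3)(=CHPh) (3 mol %), 2-methyl-2-butene (large excess)/CH2Cl2, 40 °C, sealed tube, 12 h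
Reagents that add atoms: 2-methyl-2-butene, CC=C(C)C
Why: Olefin cross-metathesis; the terminal allyl alkene exchanges its methylene for the isopropylidene of the excess alkene (allyl to prenyl), while the aryl ketone and the acetals are inert.

Step 5
Reactants: 8 4-hydroxybenzaldehyde
Product: 9 4-(prop-2-en-1-yloxy)benzaldehyde
Conditions: allyl bromide (1.2 equiv), K2CO3 (1.5 equiv), acetone, reflux, 5 h
Reagents that add atoms: allyl bromide, C=CCBr
Why: Williamson etherification of a single acidic phenol.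

Step 6
Reactants: 9 4-(prop-2-en-1-yloxy)benzaldehyde
Product: 11 4-hydroxy-3-(prop-2-en-1-yl)benzaldehyde, via ortho-dienone 10 (not isolated)
Conditions: neat, 220 °C, Ar, 6 h
Reagents that add atoms: none
Why: Aromatic Claisen rearrangement; the two ortho positions are equivalent, so one regioisomer forms.

Step 7
Reactants: 11 4-hydroxy-3-(prop-2-en-1-yl)benzaldehyde
Product: 12 4-(methoxymethoxy)-3-(prop-2-en-1-yl)benzaldehyde
Conditions: MOMCl (1.5 equiv), K2CO3 (2 equiv), acetone, 0 °C → reflux, 4 h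
Reagents that add atoms: chloromethyl methyl ether (MOMCl), COCCl
Why: Williamson-type O-alkylation of an unhindered phenoxide gives the acetal needed for the basic steps that follow.

Step 8
Reactants: 12 4-(methoxymethoxy)-3-(prop-2-en-1-yl)benzaldehyde
Product: 13 4-(methoxymethoxy)-3-(3-methylbut-2-en-1-yl)benzaldehyde
Conditions: second-generation Grubbs catalyst RuCl2(H2IMes)(PCy3)(=CHPh) (3 mol %), 2-methyl-2-butene (large excess)/CH2Cl2, 40 °C, sealed tube, 12 h
Reagents that add atoms: 2-methyl-2-butene, CC=C(C)C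
Why: Olefin cross-metathesis as in step 4; the aldehyde is tolerated by the ruthenium carbene.

Step 9
Reactants: 7 1-[2,4-bis(methoxymethoxy)-3-(3-methylbut-2-en-1-yl)phenyl]ethan-1-one; 13 4-(methoxymethoxy)-3-(3-methylbut-2-en-1-yl)benzaldehyde
Product: 15 (2E)-1-[2,4-bis(methoxymethoxy)-3-(3-methylbut-2-en-1-yl)phenyl]-3-[4-(methoxymethoxy)-3-(3-methylbut-2-en-1-yl)phenyl]prop-2-en-1-one, via aldol adduct 14 (not isolated)
Conditions: KOH (50% aq., 10 equiv), EtOH, rt, 36 h
Reagents that add atoms: none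
Why: Claisen–Schmidt aldol condensation; the enolate of methyl ketone 7 adds to the non-enolisable aldehyde 13 and aldol 14 loses water by E1cB elimination to the conjugated (E)-enone, forming the central C–C bond.

Step 10
Reactants: 15 (2E)-1-[2,4-bis(methoxymethoxy)-3-(3-methylbut-2-en-1-yl)phenyl]-3-[4-(methoxymethoxy)-3-(3-methylbut-2-en-1-yl)phenyl]prop-2-en-1-one
Product: 17 1-[2,4-bis(methoxymethoxy)-3-(3-methylbut-2-en-1-yl)phenyl]-3-[4-(methoxymethoxy)-3-(3-methylbut-2-en-1-yl)phenyl]propan-1-one, via copper enolate 16 (not isolated)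
Conditions: [(Ph3P)CuH]6 (0.35 equiv), H2O (3 equiv), degassed toluene, rt, Ar, 4 h
Reagents that add atoms: none
Why: Conjugate reduction with Stryker's reagent; the soft copper hydride adds only to the enone β-carbon and water protonates the copper enolate, so the isolated prenyl alkenes, the acetals and the ketone are untouched.

Step 11
Reactants: 17 1-[2,4-bis(methoxymethoxy)-3-(3-methylbut-2-en-1-yl)phenyl]-3-[4-(methoxymethoxy)-3-(3-methylbut-2-en-1-yl)phenyl]propan-1-one
Product: 19 (2R)-2-hydroxy-1-[2,4-bis(methoxymethoxy)-3-(3-methylbut-2-en-1-yl)phenyl]-3-[4-(methoxymethoxy)-3-(3-methylbut-2-en-1-yl)phenyl]propan-1-one, via sodium enolate 18 (not isolated)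
Conditions: NaN(SiMe3)2 (1.15 equiv), THF, −78 °C, 40 min; (−)-(2S,8aR)-(camphorsulfonyl)oxaziridine [(1R)-(−)-(10-camphorsulfonyl)oxaziridine] (1.5 equiv), −78 °C, 2 h; AcOH (2 equiv) in THF, −78 °C → rt
Reagents that add atoms: (−)-(2S,8aR)-(camphorsulfonyl)oxaziridine, CC1(C)[C@H]2CC[C@@]13CS(=O)(=O)[N@@]4O[C@]34C2
Why: Davis asymmetric enolate hydroxylation; the sodium (Z)-enolate attacks the oxaziridine oxygen in an SN2-type transition state, and because the (+)-reagent gives the (S)-ketols from such enolates, the (−)-reagent delivers oxygen to the face that gives the (R)-centre, which the cold AcOH quench protects from epimerisation.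

Step 12
Reactants: 19 (2R)-2-hydroxy-1-[2,4-bis(methoxymethoxy)-3-(3-methylbut-2-en-1-yl)phenyl]-3-[4-(methoxymethoxy)-3-(3-methylbut-2-en-1-yl)phenyl]propan-1-one
Product: 20 glycybridin C, (2R)-1-[2,4-dihydroxy-3-(3-methylbut-2-en-1-yl)phenyl]-2-hydroxy-3-[4-hydroxy-3-(3-methylbut-2-en-1-yl)phenyl]propan-1-one
Conditions: 3 M aq. HCl–MeOH (1:4), 35–40 °C, 2–4 h (monitored); NaHCO3 work-up
Reagents that add atoms: none
Why: Acid-catalysed acetal methanolysis removes the three MOM ethers under conditions too mild to enolise the aryl ketone or cyclise the ortho-prenylphenols to chromans, so the (R)-centre is untouched.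

## Compound list

1 | 2,4-dihydroxyacetophenone | CC(=O)c1ccc(O)cc1O | starting material
2 | 1-[2-hydroxy-4-(prop-2-en-1-yloxy)phenyl]ethan-1-one | CC(=O)c1ccc(OCC=C)cc1O | intermediate
3 | 4-acetyl-5-hydroxy-6-(prop-2-en-1-yl)cyclohexa-2,4-dien-1-one (racemic ortho-dienone) | CC(=O)C1=C(O)C(CC=C)C(=O)C=C1 | intermediate (not isolated)
4 | 1-[2,4-dihydroxy-3-(prop-2-en-1-yl)phenyl]ethan-1-one | CC(=O)c1ccc(O)c(CC=C)c1O | intermediate
5 | disodium 4-acetyl-2-(prop-2-en-1-yl)benzene-1,3-bis(olate) | CC(=O)c1ccc([O-])c(CC=C)c1[O-].[Na+].[Na+] | intermediate (not isolated)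
6 | 1-[2,4-bis(methoxymethoxy)-3-(prop-2-en-1-yl)phenyl]ethan-1-one | CC(=O)c1ccc(OCOC)c(CC=C)c1OCOC | intermediate
7 | 1-[2,4-bis(methoxymethoxy)-3-(3-methylbut-2-en-1-yl)phenyl]ethan-1-one | CC(=O)c1ccc(OCOC)c(CC=C(C)C)c1OCOC | intermediate
8 | 4-hydroxybenzaldehyde | O=Cc1ccc(O)cc1 | starting material
9 | 4-(prop-2-en-1-yloxy)benzaldehyde | O=Cc1ccc(OCC=C)cc1 | intermediate
10 | 4-oxo-3-(prop-2-en-1-yl)cyclohexa-1,5-diene-1-carbaldehyde (racemic ortho-dienone) | O=CC1=CC(CC=C)C(=O)C=C1 | intermediate (not isolated)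
11 | 4-hydroxy-3-(prop-2-en-1-yl)benzaldehyde | O=Cc1ccc(O)c(CC=C)c1 | intermediate
12 | 4-(methoxymethoxy)-3-(prop-2-en-1-yl)benzaldehyde | O=Cc1ccc(OCOC)c(CC=C)c1 | intermediate
13 | 4-(methoxymethoxy)-3-(3-methylbut-2-en-1-yl)benzaldehyde | O=Cc1ccc(OCOC)c(CC=C(C)C)c1 | intermediate
14 | 3-hydroxy-1-[2,4-bis(methoxymethoxy)-3-(3-methylbut-2-en-1-yl)phenyl]-3-[4-(methoxymethoxy)-3-(3-methylbut-2-en-1-yl)phenyl]propan-1-one (racemic aldol) | CC(C)=CCc1cc(C(O)CC(=O)c2ccc(OCOC)c(CC=C(C)C)c2OCOC)ccc1OCOC | intermediate (not isolated)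
15 | (2E)-1-[2,4-bis(methoxymethoxy)-3-(3-methylbut-2-en-1-yl)phenyl]-3-[4-(methoxymethoxy)-3-(3-methylbut-2-en-1-yl)phenyl]prop-2-en-1-one | CC(C)=CCc1cc(/C=C/C(=O)c2ccc(OCOC)c(CC=C(C)C)c2OCOC)ccc1OCOC | intermediate
16 | triphenylphosphine-ligated copper (Z)-enolate of 17 | CC(C)=CCc1cc(C/C=C(\O[Cu-][P+](c2ccccc2)(c2ccccc2)c2ccccc2)c2ccc(OCOC)c(CC=C(C)C)c2OCOC)ccc1OCOC | intermediate (not isolated)
17 | 1-[2,4-bis(methoxymethoxy)-3-(3-methylbut-2-en-1-yl)phenyl]-3-[4-(methoxymethoxy)-3-(3-methylbut-2-en-1-yl)phenyl]propan-1-one | CC(C)=CCc1cc(CCC(=O)c2ccc(OCOC)c(CC=C(C)C)c2OCOC)ccc1OCOC | intermediate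
18 | sodium (Z)-enolate of 17 | CC(C)=CCc1cc(C/C=C(\[O-])c2ccc(OCOC)c(CC=C(C)C)c2OCOC)ccc1OCOC.[Na+] | intermediate (not isolated)
19 | (2R)-2-hydroxy-1-[2,4-bis(methoxymethoxy)-3-(3-methylbut-2-en-1-yl)phenyl]-3-[4-(methoxymethoxy)-3-(3-methylbut-2-en-1-yl)phenyl]propan-1-one | CC(C)=CCc1cc(C[C@@H](O)C(=O)c2ccc(OCOC)c(CC=C(C)C)c2OCOC)ccc1OCOC | intermediate
20 | glycybridin C, (2R)-1-[2,4-dihydroxy-3-(3-methylbut-2-en-1-yl)phenyl]-2-hydroxy-3-[4-hydroxy-3-(3-methylbut-2-en-1-yl)phenyl]propan-1-one | CC(C)=CCc1cc(C[C@@H](O)C(=O)c2ccc(O)c(CC=C(C)C)c2O)ccc1O | target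

## Step count and risks

Total steps: 12. Longest linear sequence: 8 steps (steps 1, 2, 3, 4, 9, 10, 11, 12; steps 5–8 are the second branch).

**Step 11 (most likely to fail).** The ortho-alkoxy aryl ketone may give a lower ee than simple propiophenones, and the sense of induction rests on analogy. Fallback: set out from chalcone 15 and come back at 19; steps 10 and 11 are then not needed. Juliá–Colonna epoxidation of 15 (poly-L-leucine, urea–H2O2, DBU, THF, rt) gives the (2R,3S)-epoxy ketone F1; poly-L-amino acids give this enantiomer with chalcones, and the isolated prenyl alkenes do not react with the hydroperoxide anion. MgBr2·OEt2 (Et2O–toluene, −30 °C) opens the chelated epoxide at the electron-rich benzylic carbon to give the bromohydrin F2 as a mixture of C-3 epimers. F2 is (2S) by name only because CHBr outranks the carbonyl carbon; the arrangement in space at C-2 is that of 19. Bu3SnH/AIBN (toluene, 80 °C) then removes the benzylic bromine by a radical chain to give 19. The C-2–O bond is never broken, so the configuration set in the epoxidation is carried through.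

**Step 12.** Acid may erode the ee of the free α-ketol or close an ortho-prenylphenol to a chroman. Fallback: set out from 17 and come back at 20, so that the stereocentre never meets acid. The same HCl–MeOH treatment is applied to achiral 17 to give the triphenol dihydrochalcone F3. Allyl bromide with Cs2CO3 (DMF, 50 °C) gives the tris(allyl ether) F4. NaN(SiMe3)2 (THF, −78 °C) gives the sodium enolate F5, which is oxidised with the same (−)-oxaziridine and quenched cold with AcOH to the (2R)-hydroxy ketone tris(allyl ether) F6. Pd(PPh3)4 (zerovalent palladium, 5 mol %) with morpholine (THF, rt) transfers the three O-allyl groups to the amine under neutral conditions and gives 20. The C-prenyl groups are not allylic leaving groups and stay.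

**Step 10.** The air-sensitive hydride may give incomplete conversion or some over-reduction to the saturated alcohol. Fallback: set out from 15 and come back at 17 by 1,2-reduction and redox isomerisation instead of hydride conjugate addition. NaBH4/CeCl3·7H2O (MeOH–THF, −20 °C) reduces only the carbonyl group to give the allylic alcohol F7. CpRuCl(PPh3)2 (5 mol %) with Et3NH·PF6 (10 mol %) in dioxane at 100 °C isomerises the allylic alcohol to the saturated ketone 17 by a ruthenium hydride shift that needs the allylic hydroxyl, so the prenyl alkenes are left alone.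

## Further compounds

F1 | step 11 | [(2R,3S)-3-[4-(methoxymethoxy)-3-(3-methylbut-2-en-1-yl)phenyl]oxiran-2-yl][2,4-bis(methoxymethoxy)-3-(3-methylbut-2-en-1-yl)phenyl]methanone | CC(C)=CCc1cc([C@@H]2O[C@H]2C(=O)c3ccc(OCOC)c(CC=C(C)C)c3OCOC)ccc1OCOC
F2 | step 11 | (2S)-3-bromo-2-hydroxy-1-[2,4-bis(methoxymethoxy)-3-(3-methylbut-2-en-1-yl)phenyl]-3-[4-(methoxymethoxy)-3-(3-methylbut-2-en-1-yl)phenyl]propan-1-one (C-3 epimers) | CC(C)=CCc1cc(C(Br)[C@@H](O)C(=O)c2ccc(OCOC)c(CC=C(C)C)c2OCOC)ccc1OCOC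
F3 | step 12 | 1-[2,4-dihydroxy-3-(3-methylbut-2-en-1-yl)phenyl]-3-[4-hydroxy-3-(3-methylbut-2-en-1-yl)phenyl]propan-1-one | CC(C)=CCc1cc(CCC(=O)c2ccc(O)c(CC=C(C)C)c2O)ccc1O
F4 | step 12 | 1-[3-(3-methylbut-2-en-1-yl)-2,4-bis(prop-2-en-1-yloxy)phenyl]-3-[3-(3-methylbut-2-en-1-yl)-4-(prop-2-en-1-yloxy)phenyl]propan-1-one | CC(C)=CCc1cc(CCC(=O)c2ccc(OCC=C)c(CC=C(C)C)c2OCC=C)ccc1OCC=C
F5 | step 12 | sodium (Z)-enolate of F4 (not isolated) | CC(C)=CCc1cc(C/C=C(\[O-])c2ccc(OCC=C)c(CC=C(C)C)c2OCC=C)ccc1OCC=C.[Na+]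
F6 | step 12 | (2R)-2-hydroxy-1-[3-(3-methylbut-2-en-1-yl)-2,4-bis(prop-2-en-1-yloxy)phenyl]-3-[3-(3-methylbut-2-en-1-yl)-4-(prop-2-en-1-yloxy)phenyl]propan-1-one | CC(C)=CCc1cc(C[C@@H](O)C(=O)c2ccc(OCC=C)c(CC=C(C)C)c2OCC=C)ccc1OCC=C
F7 | step 10 | (2E)-1-[2,4-bis(methoxymethoxy)-3-(3-methylbut-2-en-1-yl)phenyl]-3-[4-(methoxymethoxy)-3-(3-methylbut-2-en-1-yl)phenyl]prop-2-en-1-ol (racemic) | CC(C)=CCc1cc(/C=C/C(O)c2ccc(OCOC)c(CC=C(C)C)c2OCOC)ccc1OCOC
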